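**Retrosynthetic overview**

1. The route rests on one feature: the C3 oxygen and C7, the carbon benzylic to the 4-oxygenated 3,5-dimethoxyphenyl ring, can be tied into a six-membered ring O–C3–C4–C5–C6–C7 (a 2-aryl-tetrahydropyran). Its chair relays the C3 configuration to C5, and its benzylic C7–O bond can later be cut reductively.
2. Target ⇐ hydrogenolysis of two benzyl ethers ⇐ acetylation of C3–OH ⇐ Et3SiH/BF3·OEt2 cleavage of the C7–O bond of the tetrahydropyran that carries the inverted C5 acetate.
3. That acetate ⇐ Mitsunobu inversion with acetic acid of the all-cis tetrahydropyran-4-ol ⇐ methanolysis of the Prins trifluoroacetate.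
4. Tetrahydropyran (the only ring formed, closed in one step) ⇐ Prins cyclisation of (R)-1-(4-benzyloxy-3-methoxyphenyl)hex-5-en-3-ol with 4-benzyloxy-3,5-dimethoxybenzaldehyde, forming C6–C7, O–C7 and C5–O.
5. Homoallylic alcohol ⇐ asymmetric allylboration of the 3-arylpropanal made from eugenol (benzylation, hydroboration–oxidation, alcohol oxidation); aldehyde partner ⇐ benzylation of syringaldehyde.

Key step: step 6

Remark: chain locants C1–C7 run from the carbon on the 4-hydroxy-3-methoxyphenyl ring (C1) to the carbon on the 4-hydroxy-3,5-dimethoxyphenyl ring (C7); with these the target is the (3R,5S), 3,5-syn diacetate.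

**Route**

Step 1
Reactants: 1 eugenol
Product: 2 4-allyl-1-(benzyloxy)-2-methoxybenzene
Conditions: BnBr, K2CO3, DMF, rt
Reagents that add atoms: benzyl bromide BrCc1ccccc1
Why: Williamson etherification of the phenoxide; the allyl group is untouched by K2CO3 at room temperature and no stereocentre is involved.

Step 2
Reactants: 2 4-allyl-1-(benzyloxy)-2-methoxybenzene
Product: 4 the primary alcohol 3-[4-(benzyloxy)-3-methoxyphenyl]propan-1-ol, via B-alkyl-9-borabicyclononane adduct 3 (not isolated)
Conditions: 9-borabicyclo[3.3.1]nonane (9-BBN), THF, 0 °C → rt; then NaOH, H2O2, H2O, 0 °C → rt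
Reagents that add atoms: hydrogen peroxide OO
Why: Hydroboration–oxidation; the bulky borane adds anti-Markovnikov to the terminal alkene and the C–B bond is oxidised to C–OH, the aryl benzyl ether being inert.

Step 3
Reactants: 4 3-[4-(benzyloxy)-3-methoxyphenyl]propan-1-ol
Product: 5 3-[4-(benzyloxy)-3-methoxyphenyl]propanal
Conditions: TEMPO (cat.), PhI(OAc)2, CH2Cl2, rt
Reagents that add atoms: none
Why: Oxoammonium-mediated (TEMPO) oxidation of a primary alcohol stops cleanly at the aldehyde and should leave the O-protected arene alone.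

Step 4
Reactants: 5 3-[4-(benzyloxy)-3-methoxyphenyl]propanal; 6 allylmagnesium bromide
Product: 9 (3R)-1-[4-(benzyloxy)-3-methoxyphenyl]hex-5-en-3-ol, via B-allyldiisopinocampheylborane 7 (not isolated), via diisopinocampheylborinate ester 8 (not isolated)
Conditions: (−)-Ipc2BOMe [from (+)-α-pinene], Et2O, −78 °C → rt; then 5, −78 °C; then NaOH, H2O2, rt
Reagents that add atoms: none
Why: Brown asymmetric allylboration through a closed chair transition state; the allylborane of the (+)-α-pinene series delivers allyl to the Si face of an unbranched aliphatic aldehyde, which sets C3 as R, and high enantiomeric purity is expected.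

Step 5
Reactants: 10 syringaldehyde
Product: 11 4-(benzyloxy)-3,5-dimethoxybenzaldehyde
Conditions: BnBr, K2CO3, DMF, 60 °C
Reagents that add atoms: benzyl bromide BrCc1ccccc1
Why: Williamson etherification; gentle heating compensates for the flanking methoxy groups and the aldehyde is inert to carbonate.

Step 6
Reactants: 9 (3R)-1-[4-(benzyloxy)-3-methoxyphenyl]hex-5-en-3-ol; 11 4-(benzyloxy)-3,5-dimethoxybenzaldehyde
Product: 13 (2R,4S,6R)-2-[4-(benzyloxy)-3,5-dimethoxyphenyl]-6-{2-[4-(benzyloxy)-3-methoxyphenyl]ethyl}oxan-4-yl trifluoroacetate (all-cis), via (E)-oxocarbenium trifluoroacetate 12 (not isolated)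
Conditions: CF3CO2H (excess), CH2Cl2, 0 °C → rt; cold aq. NaHCO3 work-up
Reagents that add atoms: trifluoroacetic acid OC(=O)C(F)(F)F
Why: Acid-promoted condensation of the C3 hydroxyl of 9 with aldehyde 11 gives a hemiacetal that ionises to the (E)-aryl oxocarbenium ion 12, whose carbon (C7) is attacked by the terminal alkene carbon C6, forming C6–C7 and a secondary C5 cation that trifluoroacetate captures; this is the Prins cyclisation of a homoallylic alcohol with an aryl aldehyde, an established route to 2,4,6-trisubstituted tetrahydropyran-4-yl esters. The single ring O–C3–C4–C5–C6–C7 closes in the 6-endo-trig mode through a chair transition state. C7 is set by that chair, in which the C3 arylethyl chain and the C7 aryl group both lie equatorial, so the aryl-bearing carbon is cis to the C3 substituent (2R of the ring); C5 is set by equatorial capture of the tetrahydropyranyl cation by trifluoroacetate, cis to both (4S of the ring), which corresponds to the 3,5-anti relationship. The step needs diastereoselection relative to C3 and retention of the C3 configuration: the first follows from the equatorial preference of the C3 chain, the second from the carbinol being aliphatic, so that the aryl-conjugated ion 12 is the favoured partner of any 2-oxonia-Cope equilibrium and the C3–O bond has no tendency to ionise. The 4-benzyloxy group, twisted between two methoxy groups, donates only weakly, which should keep 12 reactive enough to cyclise faster than allyl transfer, and aryl benzyl ethers should tolerate CF3CO2H in CH2Cl2 at or below room temperature for the short reaction time.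

Step 7
Reactants: 13 all-cis tetrahydropyran-4-yl trifluoroacetate (used crude)
Product: 14 (2R,4S,6R)-2-[4-(benzyloxy)-3,5-dimethoxyphenyl]-6-{2-[4-(benzyloxy)-3-methoxyphenyl]ethyl}oxan-4-ol (all-cis)
Conditions: K2CO3, MeOH, rt
Reagents that add atoms: none
Why: Transesterification (methanolysis) of the highly electrophilic trifluoroacetate at the acyl carbon; the C5–O bond is not broken, so the configuration is kept.

Step 8
Reactants: 14 all-cis tetrahydropyran-4-ol
Product: 15 (2R,4R,6R)-2-[4-(benzyloxy)-3,5-dimethoxyphenyl]-6-{2-[4-(benzyloxy)-3-methoxyphenyl]ethyl}oxan-4-yl acetate (acetate trans to the two cis ring substituents)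
Conditions: AcOH, PPh3, DIAD, THF, 0 °C → rt
Reagents that add atoms: acetic acid CC(=O)O
Why: Mitsunobu esterification; acetate displaces the equatorial alkoxyphosphonium group by SN2 with inversion at C5, which turns the 3,5-anti into the required 3,5-syn relationship and installs the C5 acetate directly.

Step 9
Reactants: 15 tetrahydropyran-4-yl acetate with inverted C5
Product: 16 (3R,5S)-1-[4-(benzyloxy)-3-methoxyphenyl]-7-[4-(benzyloxy)-3,5-dimethoxyphenyl]-3-hydroxyheptan-5-yl acetate
Conditions: Et3SiH (excess), BF3·OEt2, CH2Cl2, −20 °C → rt; aq. NaHCO3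
Reagents that add atoms: none
Why: Ionic hydrogenation of a benzylic ether: BF3 activates the ring oxygen, the C7–O bond ionises to the alkoxyaryl-stabilised benzylic cation and Et3SiH delivers hydride to C7, which becomes CH2 (its stereocentre is erased), while the C3–O and C5–O bonds are never broken; a 5→3 acetyl shift, should it occur, is harmless because step 10 acetylates the remaining hydroxyl.

Step 10
Reactants: 16 ring-opened hydroxy acetate
Product: 17 (3R,5S)-1-[4-(benzyloxy)-3-methoxyphenyl]-7-[4-(benzyloxy)-3,5-dimethoxyphenyl]heptane-3,5-diyl diacetate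
Conditions: Ac2O, pyridine, DMAP (cat.), CH2Cl2, rt
Reagents that add atoms: acetic anhydride CC(=O)OC(C)=O
Why: DMAP-catalysed acylation of the secondary C3 alcohol at oxygen, without change at either stereocentre.

Step 11
Reactants: 17 bis-benzyl ether diacetate
Product: 18 (3R,5S)-1-(4-hydroxy-3-methoxyphenyl)-7-(4-hydroxy-3,5-dimethoxyphenyl)heptane-3,5-diyl diacetate (CNP0327377.1)
Conditions: H2 (1 atm), 10% Pd/C, EtOAc, rt
Reagents that add atoms: none
Why: Catalytic hydrogenolysis of the two aryl benzyl ethers; alkyl acetates are inert and no benzylic C–O bond remains in the chain, so nothing else should be cleaved.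

**Compound list**

1 | eugenol | COc1cc(CC=C)ccc1O | starting material
2 | 4-allyl-1-(benzyloxy)-2-methoxybenzene | COc1cc(CC=C)ccc1OCc1ccccc1 | intermediate
3 | 9-{3-[4-(benzyloxy)-3-methoxyphenyl]propyl}-9-borabicyclo[3.3.1]nonane (not isolated) | COc1cc(CCCB2C3CCCC2CCC3)ccc1OCc1ccccc1 | intermediate
4 | 3-[4-(benzyloxy)-3-methoxyphenyl]propan-1-ol | COc1cc(CCCO)ccc1OCc1ccccc1 | intermediate
5 | 3-[4-(benzyloxy)-3-methoxyphenyl]propanal | COc1cc(CCC=O)ccc1OCc1ccccc1 | intermediate
6 | allylmagnesium bromide | C=CC[Mg]Br | starting material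
7 | B-allyldiisopinocampheylborane of the (+)-α-pinene series (not isolated) | C=CCB([C@@H]1C[C@@H]2C[C@H]([C@H]1C)C2(C)C)[C@@H]1C[C@@H]2C[C@H]([C@H]1C)C2(C)C | intermediate
8 | (3R)-1-[4-(benzyloxy)-3-methoxyphenyl]hex-5-en-3-yl diisopinocampheylborinate (not isolated) | COc1cc(CC[C@@H](OB([C@@H]2C[C@@H]3C[C@H]([C@H]2C)C3(C)C)[C@@H]2C[C@@H]3C[C@H]([C@H]2C)C3(C)C)CC=C)ccc1OCc1ccccc1 | intermediate
9 | (3R)-1-[4-(benzyloxy)-3-methoxyphenyl]hex-5-en-3-ol | COc1cc(CC[C@@H](O)CC=C)ccc1OCc1ccccc1 | intermediate
10 | syringaldehyde | COc1cc(C=O)cc(OC)c1O | starting material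
11 | 4-(benzyloxy)-3,5-dimethoxybenzaldehyde | COc1cc(C=O)cc(OC)c1OCc1ccccc1 | intermediate
12 | (E)-oxocarbenium trifluoroacetate from 9 and 11 (not isolated) | COc1cc(CC[C@@H](/[O+]=C/c2cc(OC)c(OCc3ccccc3)c(OC)c2)CC=C)ccc1OCc1ccccc1.[O-]C(=O)C(F)(F)F | intermediate
13 | (2R,4S,6R)-2-[4-(benzyloxy)-3,5-dimethoxyphenyl]-6-{2-[4-(benzyloxy)-3-methoxyphenyl]ethyl}oxan-4-yl trifluoroacetate | COc1cc(CC[C@@H]2C[C@H](OC(=O)C(F)(F)F)C[C@H](c3cc(OC)c(OCc4ccccc4)c(OC)c3)O2)ccc1OCc1ccccc1 | intermediate
14 | (2R,4S,6R)-2-[4-(benzyloxy)-3,5-dimethoxyphenyl]-6-{2-[4-(benzyloxy)-3-methoxyphenyl]ethyl}oxan-4-ol | COc1cc(CC[C@@H]2C[C@H](O)C[C@H](c3cc(OC)c(OCc4ccccc4)c(OC)c3)O2)ccc1OCc1ccccc1 | intermediate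
15 | (2R,4R,6R)-2-[4-(benzyloxy)-3,5-dimethoxyphenyl]-6-{2-[4-(benzyloxy)-3-methoxyphenyl]ethyl}oxan-4-yl acetate | COc1cc(CC[C@@H]2C[C@@H](OC(C)=O)C[C@H](c3cc(OC)c(OCc4ccccc4)c(OC)c3)O2)ccc1OCc1ccccc1 | intermediate
16 | (3R,5S)-1-[4-(benzyloxy)-3-methoxyphenyl]-7-[4-(benzyloxy)-3,5-dimethoxyphenyl]-3-hydroxyheptan-5-yl acetate | COc1cc(CC[C@@H](O)C[C@@H](OC(C)=O)CCc2cc(OC)c(OCc3ccccc3)c(OC)c2)ccc1OCc1ccccc1 | intermediate
17 | (3R,5S)-1-[4-(benzyloxy)-3-methoxyphenyl]-7-[4-(benzyloxy)-3,5-dimethoxyphenyl]heptane-3,5-diyl diacetate | COc1cc(CC[C@@H](OC(C)=O)C[C@@H](OC(C)=O)CCc2cc(OC)c(OCc3ccccc3)c(OC)c2)ccc1OCc1ccccc1 | intermediate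
18 | (3R,5S)-1-(4-hydroxy-3-methoxyphenyl)-7-(4-hydroxy-3,5-dimethoxyphenyl)heptane-3,5-diyl diacetate | COc1cc(CC[C@H](C[C@H](CCc2cc(OC)c(O)c(OC)c2)OC(C)=O)OC(C)=O)ccc1O | target

**Step count**

Total: 11 steps. Longest linear sequence: 10 steps (steps 1–4, then 6–11); step 5 is the one-step side branch.

**Steps most likely to fail**

1. Step 6 (Prins cyclisation). The aryl-stabilised oxocarbenium ion may cyclise slowly, so that 2-oxonia-Cope allyl transfer and aldehyde exchange erode the C3 configuration and give symmetric tetrahydropyrans, and prolonged acid may start to cleave the benzyl ethers. The fallback generates the same ion without water or free aldehyde, by the segment-coupling Prins route through an α-acetoxy ether, and sets out from 9 and 11. Oxidation of 11 (NaClO2, NaH2PO4, 2-methylbut-2-ene, tBuOH/H2O) should give 4-(benzyloxy)-3,5-dimethoxybenzoic acid F1. Esterification with 9 (DCC, DMAP, CH2Cl2) should give (3R)-1-[4-(benzyloxy)-3-methoxyphenyl]hex-5-en-3-yl 4-(benzyloxy)-3,5-dimethoxybenzoate F2. Reductive acetylation (iBu2AlH, CH2Cl2, −78 °C; then Ac2O, pyridine, DMAP) should give the α-acetoxy ether F3. BF3·OEt2 with AcOH at 0 °C should then close the ring to the all-cis tetrahydropyran-4-yl acetate F4, and K2CO3 in MeOH returns the route at 14.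

2. Step 9 (reductive ring opening). Ionisation of the C7–O bond may be incomplete because the 4-benzyloxy group is twisted out of conjugation, the C7 cation may be intercepted by the C5 acetate carbonyl and reduced at the wrong carbon, or the Lewis acid may remove the hindered benzyl group. The fallback changes the activation mode and sets out from 15. Hydrogenolysis (H2, Pd(OH)2/C, AcOH, rt) should remove both benzyl groups and then cleave the ring C7–O bond, now activated by the free para-hydroxyl as in the hydrogenolysis of 4-hydroxyaryl cyclic ether lignans. This should give (3R,5S)-3-hydroxy-1-(4-hydroxy-3-methoxyphenyl)-7-(4-hydroxy-3,5-dimethoxyphenyl)heptan-5-yl acetate F5. Peracetylation (Ac2O, pyridine, DMAP) should give the tetraacetate F6, and pyrrolidine in CH2Cl2 at 0 °C should aminolyse only the two aryl acetates, which returns the route at 18.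

3. Step 8 (Mitsunobu inversion). The activated ring alcohol may eliminate to a dihydropyran, or displacement by the weakly acidic acetic acid may stall. The fallback is an oxidation–reduction inversion and sets out from 14. Dess–Martin periodinane in CH2Cl2 should give (2R,6R)-2-[4-(benzyloxy)-3,5-dimethoxyphenyl]-6-{2-[4-(benzyloxy)-3-methoxyphenyl]ethyl}oxan-4-one F7. LiBH(sBu)3 in THF at −78 °C should deliver hydride from the equatorial direction to give the axial alcohol, the (2R,4R,6R)-oxan-4-ol F8, and Ac2O, pyridine, DMAP returns the route at 15.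

**Further compounds**

F1 | step 6 | 4-(benzyloxy)-3,5-dimethoxybenzoic acid | COc1cc(C(=O)O)cc(OC)c1OCc1ccccc1
F2 | step 6 | (3R)-1-[4-(benzyloxy)-3-methoxyphenyl]hex-5-en-3-yl 4-(benzyloxy)-3,5-dimethoxybenzoate | COc1cc(CC[C@@H](OC(=O)c2cc(OC)c(OCc3ccccc3)c(OC)c2)CC=C)ccc1OCc1ccccc1
F3 | step 6 | acetoxy[4-(benzyloxy)-3,5-dimethoxyphenyl]methyl ether of 9 (both epimers at the acetal carbon) | COc1cc(CC[C@@H](OC(OC(C)=O)c2cc(OC)c(OCc3ccccc3)c(OC)c2)CC=C)ccc1OCc1ccccc1
F4 | step 6 | (2R,4S,6R)-2-[4-(benzyloxy)-3,5-dimethoxyphenyl]-6-{2-[4-(benzyloxy)-3-methoxyphenyl]ethyl}oxan-4-yl acetate | COc1cc(CC[C@@H]2C[C@H](OC(C)=O)C[C@H](c3cc(OC)c(OCc4ccccc4)c(OC)c3)O2)ccc1OCc1ccccc1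
F5 | step 9 | (3R,5S)-3-hydroxy-1-(4-hydroxy-3-methoxyphenyl)-7-(4-hydroxy-3,5-dimethoxyphenyl)heptan-5-yl acetate | COc1cc(CC[C@@H](O)C[C@@H](OC(C)=O)CCc2cc(OC)c(O)c(OC)c2)ccc1O
F6 | step 9 | (3R,5S)-1-(4-acetoxy-3-methoxyphenyl)-7-(4-acetoxy-3,5-dimethoxyphenyl)heptane-3,5-diyl diacetate | COc1cc(CC[C@@H](OC(C)=O)C[C@@H](OC(C)=O)CCc2cc(OC)c(OC(C)=O)c(OC)c2)ccc1OC(C)=O
F7 | step 8 | (2R,6R)-2-[4-(benzyloxy)-3,5-dimethoxyphenyl]-6-{2-[4-(benzyloxy)-3-methoxyphenyl]ethyl}oxan-4-one | COc1cc(CC[C@@H]2CC(=O)C[C@H](c3cc(OC)c(OCc4ccccc4)c(OC)c3)O2)ccc1OCc1ccccc1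
F8 | step 8 | (2R,4R,6R)-2-[4-(benzyloxy)-3,5-dimethoxyphenyl]-6-{2-[4-(benzyloxy)-3-methoxyphenyl]ethyl}oxan-4-ol | COc1cc(CC[C@@H]2C[C@@H](O)C[C@H](c3cc(OC)c(OCc4ccccc4)c(OC)c3)O2)ccc1OCc1ccccc1
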